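**Plan**

Retrosynthesis: the isoflavone is cut at C2 (O1–C2 and C2–C3, a one-carbon unit), then at C4a–C8a of ring A (Claisen closure of a linear methyl 8-aryl-3,5,7-trioxooctanoate), then at C4–C4a (arylacetic N-methoxy-N-methylamide plus the trianion of methyl 3,5-dioxohexanoate), and last at C3–C1' and C3'–CH2 of ring B.
Forward: ring B is bought as 2-bromo-3-hydroxy-4-methoxybenzaldehyde and elaborated (formyl to phenol, side chain by oxetane opening, acetate unit by cross-coupling); the polyketide chain is attached; ring A is folded from the chain; ring C is closed last by one-carbon insertion; hydrogenolysis frees the two ring B phenols.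
Enabling feature: ring A is a phloroglucinol acylated at C4a, the cyclized form of the chain C4–C4a–C5–C6–C7–C8–C8a with C8a at the ester oxidation level and C5, C7 as ketones.
Stereochemistry: the target has no stereocentre and no stereogenic double bond, so nothing needs to be controlled.

Key step: step 10

Remark: the tertiary alcohol is carried unprotected from step 4 on, at the cost of one extra equivalent of organometallic base in steps 6, 7 and 9; compound 1 (the known bromination product of isovanillin) and the zinc reagent 10 are taken as purchased.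

**Route**

Step 1
Reactants: 1 2-bromo-3-hydroxy-4-methoxybenzaldehyde
Product: 2 3-(benzyloxy)-2-bromo-4-methoxybenzaldehyde
Conditions: BnBr, K2CO3, DMF, rt
Reagents that add atoms: benzyl bromide, BrCc1ccccc1
Why: Williamson ether synthesis, in which the phenoxide formed with K2CO3 displaces bromide from benzyl bromide while the aldehyde and the aryl bromide are untouched.

Step 2
Reactants: 2 3-(benzyloxy)-2-bromo-4-methoxybenzaldehyde
Product: 4 3-(benzyloxy)-2-bromo-4-methoxyphenol, via aryl formate 3 (not isolated)
Conditions: mCPBA, CH2Cl2, 0 °C → rt; then K2CO3 (cat.), MeOH, rt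
Reagents that add atoms: 3-chloroperoxybenzoic acid, OOC(=O)c1cccc(Cl)c1
Why: Baeyer–Villiger (Dakin-type) oxidation, in which the electron-rich aryl group carrying a para methoxy substituent should migrate in preference to hydride, followed by base-catalysed methanolysis of the formate to the phenol.

Step 3
Reactants: 4 3-(benzyloxy)-2-bromo-4-methoxyphenol
Product: 5 1,3-bis(benzyloxy)-2-bromo-4-methoxybenzene
Conditions: BnBr, K2CO3, DMF, 60 °C
Reagents that add atoms: benzyl bromide, BrCc1ccccc1
Why: Williamson ether synthesis on the hindered phenol, which gives both future ring B phenols the same hydrogenolysable protection.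

Step 4
Reactants: 5 1,3-bis(benzyloxy)-2-bromo-4-methoxybenzene; 6 2,2-dimethyloxetane
Product: 8 4-[2,6-bis(benzyloxy)-3-methoxyphenyl]-2-methylbutan-2-ol, via aryllithium 7 (not isolated)
Conditions: n-BuLi, THF, −78 °C; then 6, BF3·OEt2, −78 °C; H2O quench
Reagents that add atoms: none
Why: Bromine–lithium exchange at −78 °C is faster than deprotonation of the benzylic ether CH2 groups, and the aryllithium should open the BF3-activated oxetane by SN2 attack at its unsubstituted CH2 carbon (Lewis-acid-promoted organolithium ring opening of an oxetane), leaving the tertiary alcohol.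

Step 5
Reactants: 8 4-[2,6-bis(benzyloxy)-3-methoxyphenyl]-2-methylbutan-2-ol
Product: 9 4-[2,6-bis(benzyloxy)-3-bromo-5-methoxyphenyl]-2-methylbutan-2-ol
Conditions: NBS (1.0 equiv), MeCN, 0 °C → rt
Reagents that add atoms: N-bromosuccinimide, O=C1CCC(=O)N1Br
Why: Electrophilic aromatic bromination, expected at the CH that is ortho to one benzyloxy group and para to the other, which is the usual site of substitution in 1,2,4-trialkoxybenzenes and is more activated than the CH ortho to the methoxy group.

Step 6
Reactants: 9 4-[2,6-bis(benzyloxy)-3-bromo-5-methoxyphenyl]-2-methylbutan-2-ol; 10 (2-ethoxy-2-oxoethyl)zinc bromide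
Product: 11 ethyl 2-[2,4-bis(benzyloxy)-3-(3-hydroxy-3-methylbutyl)-5-methoxyphenyl]acetate
Conditions: 10 (2.5 equiv), Pd(dba)2 (cat.), P(t-Bu)3 (cat.), THF, rt → 60 °C
Reagents that add atoms: none
Why: Negishi-type cross-coupling of a Reformatsky reagent (palladium-catalysed α-arylation of a zinc ester enolate), in which oxidative addition of the aryl bromide to zerovalent palladium, transmetallation and reductive elimination should give the arylacetate under near-neutral conditions that tolerate the free tertiary hydroxyl when the zinc reagent is in excess.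

Step 7
Reactants: 11 ethyl 2-[2,4-bis(benzyloxy)-3-(3-hydroxy-3-methylbutyl)-5-methoxyphenyl]acetate
Product: 12 2-[2,4-bis(benzyloxy)-3-(3-hydroxy-3-methylbutyl)-5-methoxyphenyl]-N-methoxy-N-methylacetamide
Conditions: MeNH(OMe)·HCl, i-PrMgCl, THF, −20 → 0 °C
Reagents that add atoms: N,O-dimethylhydroxylamine hydrochloride, Cl.CNOC
Why: Aminolysis of the ester by the chloromagnesium amide of N,O-dimethylhydroxylamine, a standard ester-to-N-methoxy-N-methylamide conversion whose weakly basic nucleophile should not disturb the benzylic CH2 and for which the tertiary alkoxide is a spectator.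

Step 8
Reactants: 13 dehydroacetic acid
Product: 14 methyl 3,5-dioxohexanoate
Conditions: Mg(OMe)2, MeOH, reflux; then aq. HCl
Reagents that add atoms: methanol (as Mg(OMe)2 in MeOH), CO
Why: Methoxide-mediated retro-Claisen loss of the 3-acetyl group as methyl acetate and methanolysis of the lactone, the known deacetylative ring opening of dehydroacetic acid, should give the magnesium-chelated 3,5-dioxo ester.

Step 9
Reactants: 12 2-[2,4-bis(benzyloxy)-3-(3-hydroxy-3-methylbutyl)-5-methoxyphenyl]-N-methoxy-N-methylacetamide; 14 methyl 3,5-dioxohexanoate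
Product: 16 methyl 8-[2,4-bis(benzyloxy)-3-(3-hydroxy-3-methylbutyl)-5-methoxyphenyl]-3,5,7-trioxooctanoate, via trilithium trianion 15 (not isolated)
Conditions: 14 (3 equiv), LiN(i-Pr)2 (9 equiv), THF, 0 °C; then 12, −78 → 0 °C; cold aq. HCl
Reagents that add atoms: none
Why: Terminal C-acylation of a 1,3,5-tricarbonyl trianion (polyanion Claisen-type acylation), in which the last-formed and most basic carbanion at C6 should add to the N-methoxy-N-methylamide, whose chelated adduct holds until the quench and so allows only one acylation, the first equivalent of trianion being spent on the tertiary hydroxyl.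

Step 10
Reactants: 16 methyl 8-[2,4-bis(benzyloxy)-3-(3-hydroxy-3-methylbutyl)-5-methoxyphenyl]-3,5,7-trioxooctanoate
Product: 18 2-[2,4-bis(benzyloxy)-3-(3-hydroxy-3-methylbutyl)-5-methoxyphenyl]-1-(2,4,6-trihydroxyphenyl)ethan-1-one, via acylcyclohexanetrione 17 (not isolated)
Conditions: Mg(OMe)2 (excess), MeOH, rt → 50 °C; then cold aq. HCl
Reagents that add atoms: none
Why: Mg(OMe)2 should turn the triketo ester into a magnesium enolate chelate across the C3, C5 and C7 oxygens, after which the central carbon C6 of the C5/C7 diketonate (C4a of the target) adds to the ester carbonyl C1 (C8a), methoxide leaves, and trione 17 tautomerizes to the aromatic acylphloroglucinol. The closest known reaction is the base-mediated Claisen (Dieckmann-type) cyclization of 3,5,7-triketo esters to acylphloroglucinols, the laboratory counterpart of the chalcone synthase folding. Ring A closes in the 6-exo-trig mode, the attacked C=O lying outside the new six-membered ring. No stereocentre is formed. The step needs the Claisen closure to outrun the aldol modes (C2 onto the C7 ketone to a resorcylate, or the benzylic C8 onto the C3 ketone), and chelation by divalent magnesium should secure this by holding all three ketones as enolates of low electrophilicity so that the methyl ester is the only free electrophile, with aromatization after loss of methoxide making the closure irreversible. The benzyl ethers and the tertiary alcohol are inert to methanolic methoxide.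

Step 11
Reactants: 18 2-[2,4-bis(benzyloxy)-3-(3-hydroxy-3-methylbutyl)-5-methoxyphenyl]-1-(2,4,6-trihydroxyphenyl)ethan-1-one
Product: 20 3-[2,4-bis(benzyloxy)-3-(3-hydroxy-3-methylbutyl)-5-methoxyphenyl]-5,7-dihydroxy-4H-chromen-4-one, via enaminone 19 (not isolated)
Conditions: Me2NCH(OMe)2 (2.5 equiv), THF, 60 °C
Reagents that add atoms: N,N-dimethylformamide dimethyl acetal, COC(OC)N(C)C
Why: Condensation of the amide acetal at the activated benzylic methylene to the enaminone, followed by addition–elimination of an ortho phenolic hydroxyl with loss of dimethylamine, is the standard deoxybenzoin-to-isoflavone ring closure, and because the two ortho hydroxyls are equivalent only one isoflavone can form.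

Step 12
Reactants: 20 3-[2,4-bis(benzyloxy)-3-(3-hydroxy-3-methylbutyl)-5-methoxyphenyl]-5,7-dihydroxy-4H-chromen-4-one
Product: 21 3-[2,4-dihydroxy-3-(3-hydroxy-3-methylbutyl)-5-methoxyphenyl]-5,7-dihydroxy-4H-chromen-4-one
Conditions: H2 (1 atm), 10% Pd/C, EtOAc–MeOH, rt
Reagents that add atoms: none
Why: Catalytic hydrogenolysis of the two aryl benzyl ethers under neutral conditions, which avoids any acid that could cyclize the tertiary alcohol onto a freed ortho phenol to a 2,2-dimethylchroman, and which is to be stopped after uptake of two equivalents of hydrogen so that the chromone C2=C3 bond is kept.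

**Compound list**

1 | 2-bromo-3-hydroxy-4-methoxybenzaldehyde | COc1ccc(C=O)c(Br)c1O | starting material
2 | 3-(benzyloxy)-2-bromo-4-methoxybenzaldehyde | COc1ccc(C=O)c(Br)c1OCc1ccccc1 | intermediate
3 | 3-(benzyloxy)-2-bromo-4-methoxyphenyl formate (not isolated) | COc1ccc(OC=O)c(Br)c1OCc1ccccc1 | intermediate
4 | 3-(benzyloxy)-2-bromo-4-methoxyphenol | COc1ccc(O)c(Br)c1OCc1ccccc1 | intermediate
5 | 1,3-bis(benzyloxy)-2-bromo-4-methoxybenzene | COc1ccc(OCc2ccccc2)c(Br)c1OCc1ccccc1 | intermediate
6 | 2,2-dimethyloxetane | CC1(C)CCO1 | starting material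
7 | [2,6-bis(benzyloxy)-3-methoxyphenyl]lithium (not isolated) | COc1ccc(OCc2ccccc2)c([Li])c1OCc1ccccc1 | intermediate
8 | 4-[2,6-bis(benzyloxy)-3-methoxyphenyl]-2-methylbutan-2-ol | COc1ccc(OCc2ccccc2)c(CCC(C)(C)O)c1OCc1ccccc1 | intermediate
9 | 4-[2,6-bis(benzyloxy)-3-bromo-5-methoxyphenyl]-2-methylbutan-2-ol | COc1cc(Br)c(OCc2ccccc2)c(CCC(C)(C)O)c1OCc1ccccc1 | intermediate
10 | (2-ethoxy-2-oxoethyl)zinc bromide (Reformatsky reagent of ethyl bromoacetate, solution in ether) | CCOC(=O)C[Zn]Br | starting material
11 | ethyl 2-[2,4-bis(benzyloxy)-3-(3-hydroxy-3-methylbutyl)-5-methoxyphenyl]acetate | CCOC(=O)Cc1cc(OC)c(OCc2ccccc2)c(CCC(C)(C)O)c1OCc1ccccc1 | intermediate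
12 | 2-[2,4-bis(benzyloxy)-3-(3-hydroxy-3-methylbutyl)-5-methoxyphenyl]-N-methoxy-N-methylacetamide | CON(C)C(=O)Cc1cc(OC)c(OCc2ccccc2)c(CCC(C)(C)O)c1OCc1ccccc1 | intermediate
13 | dehydroacetic acid (3-acetyl-6-methyl-2H-pyran-2,4(3H)-dione) | CC(=O)C1C(=O)C=C(C)OC1=O | starting material
14 | methyl 3,5-dioxohexanoate | COC(=O)CC(=O)CC(C)=O | intermediate
15 | trilithium tris-enolate (trianion) of methyl 3,5-dioxohexanoate (not isolated) | C=C([O-])C=C([O-])C=C([O-])OC.[Li+].[Li+].[Li+] | intermediate
16 | methyl 8-[2,4-bis(benzyloxy)-3-(3-hydroxy-3-methylbutyl)-5-methoxyphenyl]-3,5,7-trioxooctanoate | COC(=O)CC(=O)CC(=O)CC(=O)Cc1cc(OC)c(OCc2ccccc2)c(CCC(C)(C)O)c1OCc1ccccc1 | intermediate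
17 | 2-{2-[2,4-bis(benzyloxy)-3-(3-hydroxy-3-methylbutyl)-5-methoxyphenyl]acetyl}cyclohexane-1,3,5-trione (not isolated) | O=C(Cc1cc(OC)c(OCc2ccccc2)c(CCC(C)(C)O)c1OCc1ccccc1)C1C(=O)CC(=O)CC1=O | intermediate
18 | 2-[2,4-bis(benzyloxy)-3-(3-hydroxy-3-methylbutyl)-5-methoxyphenyl]-1-(2,4,6-trihydroxyphenyl)ethan-1-one | O=C(Cc1cc(OC)c(OCc2ccccc2)c(CCC(C)(C)O)c1OCc1ccccc1)c1c(O)cc(O)cc1O | intermediate
19 | 2-[2,4-bis(benzyloxy)-3-(3-hydroxy-3-methylbutyl)-5-methoxyphenyl]-3-(dimethylamino)-1-(2,4,6-trihydroxyphenyl)prop-2-en-1-one (not isolated, alkene geometry not defined) | CN(C)C=C(C(=O)c1c(O)cc(O)cc1O)c1cc(OC)c(OCc2ccccc2)c(CCC(C)(C)O)c1OCc1ccccc1 | intermediate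
20 | 3-[2,4-bis(benzyloxy)-3-(3-hydroxy-3-methylbutyl)-5-methoxyphenyl]-5,7-dihydroxy-4H-chromen-4-one | COc1cc(-c2coc3cc(O)cc(O)c3c2=O)c(OCc2ccccc2)c(CCC(C)(C)O)c1OCc1ccccc1 | intermediate
21 | 3-[2,4-dihydroxy-3-(3-hydroxy-3-methylbutyl)-5-methoxyphenyl]-5,7-dihydroxy-4H-chromen-4-one | COc1cc(-c2coc3cc(O)cc(O)c3c2=O)c(O)c(CCC(C)(C)O)c1O | target

**Step count and risks**

Total steps: 12. Longest linear sequence: 11 steps (steps 1–7 and 9–12, from compound 1); step 8 is a one-step side branch.

Steps most likely to fail:

Step 10. The chain may close by an aldol mode (C2 onto the C7 ketone, or the benzylic C8 onto the C3 ketone) faster than by the Claisen mode, or it may be cut by retro-Claisen methanolysis. The fallback builds ring A from a preformed arene and sets out from amide 12. Directed ortho-lithiation of 1,3,5-tris(methoxymethoxy)benzene with n-BuLi gives 2,4,6-tris(methoxymethoxy)phenyllithium, used in excess to cover the hydroxyl. Its addition to 12 (Weinreb ketone synthesis, THF, −78 → 0 °C) should give 2-[2,4-bis(benzyloxy)-3-(3-hydroxy-3-methylbutyl)-5-methoxyphenyl]-1-[2,4,6-tris(methoxymethoxy)phenyl]ethan-1-one F1. Methanolic HCl at room temperature then cleaves the three acetals; the flanking ring B oxygens are benzylated, so the tertiary alcohol cannot cyclize. The route is rejoined at compound 18.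

Step 9. Proton transfer from the benzylic CH2 of the amide to the strongly basic trianion may compete with C-acylation and return both partners. The fallback changes the oxidation level of the electrophile and sets out from 12. Reduction with i-Bu2AlH (THF, −78 °C) should give 2-[2,4-bis(benzyloxy)-3-(3-hydroxy-3-methylbutyl)-5-methoxyphenyl]acetaldehyde F2. Aldol addition of trianion 15 at −78 °C, where addition to an aldehyde is much faster than enolization, should give racemic methyl 8-[2,4-bis(benzyloxy)-3-(3-hydroxy-3-methylbutyl)-5-methoxyphenyl]-7-hydroxy-3,5-dioxooctanoate F3. Dess–Martin oxidation of the secondary alcohol (the tertiary one is inert) removes the transient stereocentre and rejoins the route at compound 16.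

Step 4. BF3 may ionize or oligomerize the oxetane before the doubly ortho-substituted aryllithium attacks, and warming to force the reaction invites benzylic deprotonation and Wittig rearrangement of the benzyl ethers. The fallback sets out from bromide 5 and replaces the ring opening by allylation and hydration. Bromine–lithium exchange (n-BuLi, THF, −78 °C), transmetallation with CuBr·SMe2 and alkylation with prenyl bromide should give 1,3-bis(benzyloxy)-4-methoxy-2-(3-methylbut-2-en-1-yl)benzene F4. Mukaiyama hydration (Co(acac)2 cat., PhSiH3, O2, i-PrOH, rt) then adds water in the Markovnikov sense to the trisubstituted alkene and rejoins the route at compound 8.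

**Further compounds**

F1 | step 10 | 2-[2,4-bis(benzyloxy)-3-(3-hydroxy-3-methylbutyl)-5-methoxyphenyl]-1-[2,4,6-tris(methoxymethoxy)phenyl]ethan-1-one | COCOc1cc(OCOC)c(C(=O)Cc2cc(OC)c(OCc3ccccc3)c(CCC(C)(C)O)c2OCc2ccccc2)c(OCOC)c1
F2 | step 9 | 2-[2,4-bis(benzyloxy)-3-(3-hydroxy-3-methylbutyl)-5-methoxyphenyl]acetaldehyde | O=CCc1cc(OC)c(OCc2ccccc2)c(CCC(C)(C)O)c1OCc1ccccc1
F3 | step 9 | methyl 8-[2,4-bis(benzyloxy)-3-(3-hydroxy-3-methylbutyl)-5-methoxyphenyl]-7-hydroxy-3,5-dioxooctanoate (racemic) | COC(=O)CC(=O)CC(=O)CC(O)Cc1cc(OC)c(OCc2ccccc2)c(CCC(C)(C)O)c1OCc1ccccc1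
F4 | step 4 | 1,3-bis(benzyloxy)-4-methoxy-2-(3-methylbut-2-en-1-yl)benzene | COc1ccc(OCc2ccccc2)c(CC=C(C)C)c1OCc1ccccc1
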